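**Plan**

- Retrosynthesis: after the acid-labile protecting groups, the C5 side chain is cut at its Cα=Cβ bond, ring A at C7–C7a (C7–O going back to a carboxylic acid), the exocyclic alkene of the resulting half-ester by a Wittig cut, and the furan at O1–C5 and C3–C4 (Feist–Benary), which leaves an aroylacetate of protected danshensu.
- Forward: protected danshensu is acylated to the β-keto ester, the furan ring is built first, the succinate chain is attached, ring A closes second, and the danshensu acrylate is joined last before one acidic deprotection.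
- Enabling feature: ring A carries its hydroxyl on C7, next to the ring-fusion carbon C7a (the carbon bonded to the furan oxygen), and a carbon substituent on C5. This is the pattern a ketene carbon (→ C7) leaves when it bonds to the free α-carbon (→ C7a) of a furan whose β-carbon (→ C3a) holds the dienyl chain.
- Stereochemistry: both (R) centres come unchanged from sodium (R)-danshensu, and no step breaks a bond at these carbons; the E side-chain alkene comes from the decarboxylative condensation.

Key step: step 12

Remark: Ar = 2,2-dimethyl-1,3-benzodioxol-5-yl; Dan = (2R)-1-tert-butoxy-3-Ar-1-oxopropan-2-yl, the O-bound residue of tert-butyl (R)-3-Ar-2-hydroxypropanoate.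
Remark: allyl alcohol is assumed to open (triphenylphosphoranylidene)succinic anhydride in the same sense as methanol, placing the ester on the ylide carbon.

**Route**

Step 1
Reactants: 1 5-bromo-2,2-dimethyl-1,3-benzodioxole
Product: 3 acetonide-protected protocatechuic acid (2,2-dimethyl-1,3-benzodioxole-5-carboxylic acid), via aryllithium 2 (not isolated)
Conditions: n-BuLi, THF, −78 °C; CO2; then cold 1 M HCl
Reagents that add atoms: carbon dioxide, O=C=O
Why: Bromine–lithium exchange followed by carboxylation of the aryllithium is standard, and the catechol acetonide is inert to n-BuLi and to a brief cold acidic work-up.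

Step 2
Reactants: 3 2,2-dimethyl-1,3-benzodioxole-5-carboxylic acid; 4 Meldrum's acid (2,2-dimethyl-1,3-dioxane-4,6-dione)
Product: 5 aroyl Meldrum's acid 5-[Ar(hydroxy)methylidene]-2,2-dimethyl-1,3-dioxane-4,6-dione
Conditions: DCC, DMAP, CH2Cl2, 0 °C to rt
Reagents that add atoms: none
Why: Carbodiimide-mediated C-acylation of Meldrum's acid with a carboxylic acid is a routine entry to acyl Meldrum's acids and gives the enol form shown.

Step 3
Reactants: 6 sodium danshensu (sodium (R)-3-(3,4-dihydroxyphenyl)-2-hydroxypropanoate)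
Product: 7 bis-acetonide (5R)-5-(Ar-methyl)-2,2-dimethyl-1,3-dioxolan-4-one
Conditions: 2,2-dimethoxypropane, TsOH·H2O (1.1 equiv), acetone/toluene, reflux, 4 Å MS (Soxhlet)
Reagents that add atoms: 2,2-dimethoxypropane, COC(C)(C)OC
Why: Acid-catalysed transketalisation with removal of methanol should protect the catechol as its acetonide and the α-hydroxy acid as its dioxolanone in one operation, without touching the C–H bond of the stereocentre.

Step 4
Reactants: 7 (5R)-5-(Ar-methyl)-2,2-dimethyl-1,3-dioxolan-4-one
Product: 8 (R)-3-Ar-2-hydroxypropanoic acid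
Conditions: LiOH, THF/H2O, 0 °C; then 1 M HCl to pH 3
Reagents that add atoms: lithium hydroxide, [Li+].[OH-]
Why: Saponification of the activated dioxolanone (acetone is lost from the hemiketal) is fast at 0 °C, while the catechol acetonide is stable to base and the α-centre is not enolised under these conditions.

Step 5
Reactants: 8 (R)-3-Ar-2-hydroxypropanoic acid
Product: 9 tert-butyl (R)-3-Ar-2-hydroxypropanoate
Conditions: tert-butyl 2,2,2-trichloroacetimidate, CH2Cl2/cyclohexane, rt
Reagents that add atoms: tert-butyl 2,2,2-trichloroacetimidate, CC(C)(C)OC(=N)C(Cl)(Cl)Cl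
Why: Uncatalysed imidate esterification is selective for the carboxylic acid, because the secondary alcohol would need a Lewis acid to react, and it leaves the stereocentre untouched.

Step 6
Reactants: 5 aroyl Meldrum's acid; 9 tert-butyl (R)-3-Ar-2-hydroxypropanoate
Product: 11 β-keto ester Dan 3-Ar-3-oxopropanoate, via aroylketene 10 (not isolated)
Conditions: toluene, reflux
Reagents that add atoms: none
Why: Thermolysis of an acyl Meldrum's acid releases acetone and CO2 to give an acylketene that is trapped by the secondary alcohol under neutral conditions, so the lactate centre cannot epimerise.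

Step 7
Reactants: 11 β-keto ester Dan 3-Ar-3-oxopropanoate; 12 1,3-dichloroacetone
Product: 14 Dan 2-Ar-4-(chloromethyl)furan-3-carboxylate, via hydroxydihydrofuran 13 (not isolated)
Conditions: K2CO3, THF, 0 °C to rt; filter; then PPTS (cat.), toluene, 60 °C
Reagents that add atoms: none
Why: In this Feist–Benary reaction the β-keto ester adds to the very electrophilic ketone carbonyl, the aryl ketone enolate oxygen displaces one chloride (5-exo-tet) and mild acid dehydrates the carbinol to the aromatic furan, which puts CH2Cl on C4, leaves C5 free and erases the transient carbinol stereocentre.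

Step 8
Reactants: 14 Dan 2-Ar-4-(chloromethyl)furan-3-carboxylate
Product: 16 Dan 2-Ar-4-formylfuran-3-carboxylate, via alkoxysulfonium chloride 15 (not isolated)
Conditions: DMSO, NaHCO3, 90 °C
Reagents that add atoms: dimethyl sulfoxide, CS(C)=O
Why: Kornblum oxidation of the benzylic-type furylmethyl chloride proceeds by O-alkylation of DMSO and bicarbonate-induced loss of dimethyl sulfide, and bicarbonate is too weak to harm the esters or the lactate centre.

Step 9
Reactants: 17 triphenylphosphine; 18 maleic anhydride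
Product: 19 (triphenylphosphoranylidene)succinic anhydride
Conditions: acetone, rt
Reagents that add atoms: none
Why: Conjugate addition of the phosphine to maleic anhydride followed by proton transfer gives the stabilised ylide, which should precipitate from acetone.

Step 10
Reactants: 19 (triphenylphosphoranylidene)succinic anhydride; 20 allyl alcohol
Product: 21 allyl hydrogen (triphenylphosphoranylidene)succinate (4-(allyloxy)-4-oxo-3-(triphenylphosphoranylidene)butanoic acid)
Conditions: allyl alcohol/CH2Cl2, rt
Reagents that add atoms: none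
Why: Alcoholysis of the ylide anhydride is the known route to alkyl hydrogen (triphenylphosphoranylidene)succinates, with the ester ending on the ylide carbon and the free acid on the methylene arm.

Step 11
Reactants: 16 Dan 2-Ar-4-formylfuran-3-carboxylate; 21 allyl hydrogen (triphenylphosphoranylidene)succinate
Product: 22 (E)-3-(allyloxycarbonyl)-4-[5-Ar-4-(Dan-oxycarbonyl)furan-3-yl]but-3-enoic acid
Conditions: toluene, rt to 60 °C
Reagents that add atoms: none
Why: The Wittig reaction of this ester-stabilised ylide with an aryl aldehyde gives the Stobbe-type half-ester under neutral conditions with the furan trans to the ester (E), which places the CH2CO2H arm cis to the furan.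

Step 12
Reactants: 22 (E)-3-(allyloxycarbonyl)-4-[5-Ar-4-(Dan-oxycarbonyl)furan-3-yl]but-3-enoic acid
Product: 27 allyl 7-acetoxy-2-Ar-3-(Dan-oxycarbonyl)benzofuran-5-carboxylate, via mixed anhydride 23 (not isolated), via dienylketene 24 (not isolated), via dienone 25 (not isolated), via phenol 26 (not isolated)
Conditions: Ac2O, NaOAc, 100 °C
Reagents that add atoms: acetic anhydride, CC(=O)OC(C)=O
Why: Acetic anhydride converts the acid into mixed anhydride 23, from which acetate removes the allylic α-proton so that acetic acid is lost and dienylketene 24 forms, its C=C=O terminus, the exocyclic alkene and the furan C3=C2 bond (furan numbering, chain on C3) making up a 1,3,5-hexatriene. A thermal disrotatory six-electron electrocyclisation then joins the ketene carbon to the free furan α-carbon and closes the six-membered ring A (6π electrocyclic closure, new bond C7–C7a) as dienone 25, whose enolisation restores the furan and gives phenol 26, which acetic anhydride caps as acetate 27. The closest known reaction type is the Ac2O/NaOAc cyclisation of Stobbe arylidene- and furylmethylidenesuccinic half-esters to acetoxynaphthoates and acetoxybenzofurancarboxylates. No stereocentre is kept, since the sp3 carbon C7a of 25 is flattened on aromatisation. The step needs closure at the α-carbon and a chain held cis to the furan: the other ortho position carries the ester, and the E alkene from step 11 puts the CH2CO2H arm on the furan side. Acetate is too weak a base to epimerise the lactate carbon or eliminate its acyloxy group, and the buffered medium should leave the tert-butyl esters and acetonides intact.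

Step 13
Reactants: 27 allyl 7-acetoxy-2-Ar-3-(Dan-oxycarbonyl)benzofuran-5-carboxylate
Product: 29 2-Ar-3-(Dan-oxycarbonyl)-7-hydroxybenzofuran-5-carboxylic acid, via acetoxy acid 28 (not isolated)
Conditions: Pd(PPh3)4 (5 mol %), pyrrolidine (excess), THF, rt; then aq. citric acid
Reagents that add atoms: none
Why: Zerovalent palladium ionises the allyl ester (Tsuji–Trost deallylation) with pyrrolidine as allyl acceptor, and the same amine then cleaves the aryl acetate by aminolysis, while the alkyl and tert-butyl esters are inert to a secondary amine at room temperature.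

Step 14
Reactants: 29 2-Ar-3-(Dan-oxycarbonyl)-7-hydroxybenzofuran-5-carboxylic acid
Product: 30 Dan 2-Ar-7-hydroxy-5-(hydroxymethyl)benzofuran-3-carboxylate
Conditions: BH3·SMe2, THF, 0 °C to rt; MeOH quench
Reagents that add atoms: none
Why: Borane reduces a carboxylic acid through its acyloxyborane much faster than it attacks esters, so only the C5 acid should be reduced; the phenol merely consumes one hydride.

Step 15
Reactants: 30 Dan 2-Ar-7-hydroxy-5-(hydroxymethyl)benzofuran-3-carboxylate
Product: 31 Dan 2-Ar-5-formyl-7-hydroxybenzofuran-3-carboxylate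
Conditions: MnO2, CH2Cl2, rt
Reagents that add atoms: none
Why: Activated MnO2 oxidises benzylic alcohols selectively to aldehydes without over-oxidation, and the meta-placed phenol cannot form a quinone methide.

Step 16
Reactants: 9 tert-butyl (R)-3-Ar-2-hydroxypropanoate; 4 Meldrum's acid
Product: 32 malonic half-ester 3-(Dan-oxy)-3-oxopropanoic acid
Conditions: toluene, 90 °C
Reagents that add atoms: none
Why: Alcoholysis of Meldrum's acid with loss of acetone is the standard neutral route to malonic acid monoesters of secondary alcohols and does not involve the stereocentre.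

Step 17
Reactants: 31 Dan 2-Ar-5-formyl-7-hydroxybenzofuran-3-carboxylate; 32 malonic half-ester 3-(Dan-oxy)-3-oxopropanoic acid
Product: 34 protected schizotenuin A Dan (E)-3-[2-Ar-3-(Dan-oxycarbonyl)-7-hydroxybenzofuran-5-yl]prop-2-enoate, via arylidenemalonic half-ester 33 (not isolated)
Conditions: piperidine (cat.), pyridine, 60 °C
Reagents that add atoms: none
Why: Knoevenagel–Doebner condensation of an aryl aldehyde with a malonic half-ester followed by decarboxylation in pyridine gives the E cinnamate ester, as known for danshensu malonates, and the weak amine bases should not epimerise the lactate centres.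

Step 18
Reactants: 34 protected schizotenuin A
Product: 35 schizotenuin A
Conditions: TFA/H2O (9:1), 0 °C to rt, argon
Reagents that add atoms: none
Why: Acidolysis removes both tert-butyl esters as isobutene and hydrolyses the three catechol acetonides to acetone, while the two carboxylic ester links, the alkene and the stereocentres are stable to aqueous TFA at room temperature.

**Compound list**

1 | 5-bromo-2,2-dimethyl-1,3-benzodioxole | Brc1ccc2OC(C)(C)Oc2c1 | starting material
2 | (2,2-dimethyl-1,3-benzodioxol-5-yl)lithium (in situ) | [Li]c1ccc2OC(C)(C)Oc2c1 | intermediate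
3 | 2,2-dimethyl-1,3-benzodioxole-5-carboxylic acid | OC(=O)c1ccc2OC(C)(C)Oc2c1 | intermediate
4 | Meldrum's acid | CC1(C)OC(=O)CC(=O)O1 | starting material
5 | 5-[Ar(hydroxy)methylidene]-2,2-dimethyl-1,3-dioxane-4,6-dione | CC1(C)OC(=O)C(=C(O)c2ccc3OC(C)(C)Oc3c2)C(=O)O1 | intermediate
6 | sodium (R)-danshensu | O[C@H](Cc1ccc(O)c(O)c1)C(=O)[O-].[Na+] | starting material
7 | (5R)-5-(Ar-methyl)-2,2-dimethyl-1,3-dioxolan-4-one | CC1(C)O[C@H](Cc2ccc3OC(C)(C)Oc3c2)C(=O)O1 | intermediate
8 | (R)-3-Ar-2-hydroxypropanoic acid | O[C@H](Cc1ccc2OC(C)(C)Oc2c1)C(=O)O | intermediate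
9 | tert-butyl (R)-3-Ar-2-hydroxypropanoate | O[C@H](Cc1ccc2OC(C)(C)Oc2c1)C(=O)OC(C)(C)C | intermediate
10 | aroylketene 3-Ar-3-oxoprop-1-en-1-one (in situ) | O=C=CC(=O)c1ccc2OC(C)(C)Oc2c1 | intermediate
11 | Dan 3-Ar-3-oxopropanoate | O=C(CC(=O)c1ccc2OC(C)(C)Oc2c1)O[C@H](Cc1ccc2OC(C)(C)Oc2c1)C(=O)OC(C)(C)C | intermediate
12 | 1,3-dichloroacetone | ClCC(=O)CCl | starting material
13 | Dan 2-Ar-4-(chloromethyl)-4-hydroxy-4,5-dihydrofuran-3-carboxylate (in situ, both epimers at C4) | OC1(CCl)COC(-c2ccc3OC(C)(C)Oc3c2)=C1C(=O)O[C@H](Cc1ccc2OC(C)(C)Oc2c1)C(=O)OC(C)(C)C | intermediate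
14 | Dan 2-Ar-4-(chloromethyl)furan-3-carboxylate | ClCc1coc(-c2ccc3OC(C)(C)Oc3c2)c1C(=O)O[C@H](Cc1ccc2OC(C)(C)Oc2c1)C(=O)OC(C)(C)C | intermediate
15 | dimethyl(furylmethoxy)sulfonium chloride of 14 (in situ) | C[S+](C)OCc1coc(-c2ccc3OC(C)(C)Oc3c2)c1C(=O)O[C@H](Cc1ccc2OC(C)(C)Oc2c1)C(=O)OC(C)(C)C.[Cl-] | intermediate
16 | Dan 2-Ar-4-formylfuran-3-carboxylate | O=Cc1coc(-c2ccc3OC(C)(C)Oc3c2)c1C(=O)O[C@H](Cc1ccc2OC(C)(C)Oc2c1)C(=O)OC(C)(C)C | intermediate
17 | triphenylphosphine | c1ccc(cc1)P(c1ccccc1)c1ccccc1 | starting material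
18 | maleic anhydride | O=C1OC(=O)C=C1 | starting material
19 | (triphenylphosphoranylidene)succinic anhydride | O=C1CC(=P(c2ccccc2)(c2ccccc2)c2ccccc2)C(=O)O1 | intermediate
20 | allyl alcohol | OCC=C | starting material
21 | allyl hydrogen (triphenylphosphoranylidene)succinate | OC(=O)CC(=P(c1ccccc1)(c1ccccc1)c1ccccc1)C(=O)OCC=C | intermediate
22 | (E)-3-(allyloxycarbonyl)-4-[5-Ar-4-(Dan-oxycarbonyl)furan-3-yl]but-3-enoic acid | OC(=O)C/C(C(=O)OCC=C)=C\c1coc(-c2ccc3OC(C)(C)Oc3c2)c1C(=O)O[C@H](Cc1ccc2OC(C)(C)Oc2c1)C(=O)OC(C)(C)C | intermediate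
23 | acetic mixed anhydride of 22 (in situ) | CC(=O)OC(=O)C/C(C(=O)OCC=C)=C\c1coc(-c2ccc3OC(C)(C)Oc3c2)c1C(=O)O[C@H](Cc1ccc2OC(C)(C)Oc2c1)C(=O)OC(C)(C)C | intermediate
24 | dienylketene from 23 (in situ) | O=C=C/C(C(=O)OCC=C)=C\c1coc(-c2ccc3OC(C)(C)Oc3c2)c1C(=O)O[C@H](Cc1ccc2OC(C)(C)Oc2c1)C(=O)OC(C)(C)C | intermediate
25 | allyl 2-Ar-3-(Dan-oxycarbonyl)-7-oxo-7,7a-dihydrobenzofuran-5-carboxylate (in situ, both epimers at C7a) | O=C1C=C(C(=O)OCC=C)C=C2C1OC(-c3ccc4OC(C)(C)Oc4c3)=C2C(=O)O[C@H](Cc1ccc2OC(C)(C)Oc2c1)C(=O)OC(C)(C)C | intermediate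
26 | allyl 2-Ar-3-(Dan-oxycarbonyl)-7-hydroxybenzofuran-5-carboxylate (in situ) | C=CCOC(=O)c1cc(O)c2oc(-c3ccc4OC(C)(C)Oc4c3)c(C(=O)O[C@H](Cc5ccc6OC(C)(C)Oc6c5)C(=O)OC(C)(C)C)c2c1 | intermediate
27 | allyl 7-acetoxy-2-Ar-3-(Dan-oxycarbonyl)benzofuran-5-carboxylate | C=CCOC(=O)c1cc(OC(C)=O)c2oc(-c3ccc4OC(C)(C)Oc4c3)c(C(=O)O[C@H](Cc5ccc6OC(C)(C)Oc6c5)C(=O)OC(C)(C)C)c2c1 | intermediate
28 | 7-acetoxy-2-Ar-3-(Dan-oxycarbonyl)benzofuran-5-carboxylic acid (in situ) | OC(=O)c1cc(OC(C)=O)c2oc(-c3ccc4OC(C)(C)Oc4c3)c(C(=O)O[C@H](Cc5ccc6OC(C)(C)Oc6c5)C(=O)OC(C)(C)C)c2c1 | intermediate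
29 | 2-Ar-3-(Dan-oxycarbonyl)-7-hydroxybenzofuran-5-carboxylic acid | OC(=O)c1cc(O)c2oc(-c3ccc4OC(C)(C)Oc4c3)c(C(=O)O[C@H](Cc5ccc6OC(C)(C)Oc6c5)C(=O)OC(C)(C)C)c2c1 | intermediate
30 | Dan 2-Ar-7-hydroxy-5-(hydroxymethyl)benzofuran-3-carboxylate | OCc1cc(O)c2oc(-c3ccc4OC(C)(C)Oc4c3)c(C(=O)O[C@H](Cc5ccc6OC(C)(C)Oc6c5)C(=O)OC(C)(C)C)c2c1 | intermediate
31 | Dan 2-Ar-5-formyl-7-hydroxybenzofuran-3-carboxylate | O=Cc1cc(O)c2oc(-c3ccc4OC(C)(C)Oc4c3)c(C(=O)O[C@H](Cc5ccc6OC(C)(C)Oc6c5)C(=O)OC(C)(C)C)c2c1 | intermediate
32 | 3-(Dan-oxy)-3-oxopropanoic acid | OC(=O)CC(=O)O[C@H](Cc1ccc2OC(C)(C)Oc2c1)C(=O)OC(C)(C)C | intermediate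
33 | arylidenemalonic half-ester from 31 and 32 (in situ, alkene geometry not fixed) | OC(=O)C(=Cc1cc(O)c2oc(-c3ccc4OC(C)(C)Oc4c3)c(C(=O)O[C@H](Cc5ccc6OC(C)(C)Oc6c5)C(=O)OC(C)(C)C)c2c1)C(=O)O[C@H](Cc1ccc2OC(C)(C)Oc2c1)C(=O)OC(C)(C)C | intermediate
34 | protected schizotenuin A | O=C(/C=C/c1cc(O)c2oc(-c3ccc4OC(C)(C)Oc4c3)c(C(=O)O[C@H](Cc5ccc6OC(C)(C)Oc6c5)C(=O)OC(C)(C)C)c2c1)O[C@H](Cc1ccc2OC(C)(C)Oc2c1)C(=O)OC(C)(C)C | intermediate
35 | schizotenuin A | O=C(/C=C/c1cc(O)c2oc(-c3ccc(O)c(O)c3)c(C(=O)O[C@H](Cc3ccc(O)c(O)c3)C(=O)O)c2c1)O[C@H](Cc1ccc(O)c(O)c1)C(=O)O | target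

**Step count and risks**

Total steps: 18. Longest linear sequence: 13 steps (steps 3, 4, 5, 6, 7, 8, 11, 12, 13, 14, 15, 17, 18, from sodium danshensu).

Step 12. The hot acetic acid/acetic anhydride medium may strip a tert-butyl ester before the ketene forms, or the dienylketene may oligomerise faster than it closes onto the ester-bearing furan. The fallback generates the same ketene without acid or prolonged heating. It sets out from 22, which 1-chloro-N,N,2-trimethylprop-1-en-1-amine in CH2Cl2 at 0 °C should convert under neutral conditions into the acid chloride F1. Triethylamine in toluene (rt to 60 °C) then dehydrochlorinates it to dienylketene 24, and electrocyclisation and enolisation give phenol 26. The fallback rejoins the route at 26, which needs only the deallylation half of step 13 to reach 29.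

Step 7. The β-keto ester enolate may attack a CH2Cl carbon instead of the carbonyl (leading after ring closure to the isomeric 5-chloromethylfuran), the dichloroketone may be alkylated twice, or the acid dehydration may cost a tert-butyl ester. The fallback avoids an alkylating partner altogether. It sets out from 11, which is condensed with 1,3-dihydroxyacetone (dimer) and catalytic ZnCl2 in ethanol at 60 °C in a García González-type sequence (Knoevenagel condensation at the ketose carbonyl, hemiketalisation onto the aryl ketone, double dehydration) to the 4-(hydroxymethyl)furan F2. MnO2 in CH2Cl2 then oxidises it to aldehyde 16, where the route is rejoined and step 8 is no longer needed.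

Step 17. The bulky malonic half-ester may decarboxylate before it condenses, the condensation may stall on the phenoxide-bearing aldehyde, or prolonged heating in amine base may erode the lactate configuration. The fallback is a neutral Wittig olefination. It sets out from 9, which is heated with (triphenylphosphoranylidene)ketene (Ph3P=C=C=O) in toluene to give the ester ylide F3. Addition of aldehyde 31 at rt to 60 °C should give the E acrylate directly, and the route is rejoined at 34.

**Further compounds**

F1 | step 12 | (E)-3-(allyloxycarbonyl)-4-[5-Ar-4-(Dan-oxycarbonyl)furan-3-yl]but-3-enoyl chloride | ClC(=O)C/C(C(=O)OCC=C)=C\c1coc(-c2ccc3OC(C)(C)Oc3c2)c1C(=O)O[C@H](Cc1ccc2OC(C)(C)Oc2c1)C(=O)OC(C)(C)C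
F2 | step 7 | Dan 2-Ar-4-(hydroxymethyl)furan-3-carboxylate | OCc1coc(-c2ccc3OC(C)(C)Oc3c2)c1C(=O)O[C@H](Cc1ccc2OC(C)(C)Oc2c1)C(=O)OC(C)(C)C
F3 | step 17 | Dan (triphenylphosphoranylidene)acetate | O=C(C=P(c1ccccc1)(c1ccccc1)c1ccccc1)O[C@H](Cc1ccc2OC(C)(C)Oc2c1)C(=O)OC(C)(C)C
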